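**Plan**
- Retrosynthesis: the ester C–O bonds (C3 acetate, C2 benzoate) are cut first, then the two allylic C–O bonds at C2 and C5 are cut together as one O–O unit, leaving a C2=C1–C6=C5 ring diene.
- That diene (C3/C4 cis-diol as acetonide, C7 on C1) comes from shikimic acid by loss of water across C5–C6 and reduction of the carboxyl group to C7H2O.
- Forward: the carbocycle is the shikimate ring throughout; the only ring made is the 1,2-dioxine bridge of an endoperoxide, which is then cleaved at O–O. The C7 benzoate goes on before the oxygenation, the C2 benzoate and C3 acetate after it.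
- Enabling feature (C1 = olefinic carbon bearing C7H2OBz, C2 OBz, C3 OAc, C4 OH, C5 OH, C6 olefinic CH): O2 and O5 lie 1,4 to each other across the C1=C6 alkene, mutually cis and trans to the cis O3/O4 pair. This is the imprint of dioxygen adding across a ring diene on the face away from a C3/C4 acetonide.
- Stereochemistry: C3 and C4 are carried unchanged from shikimic acid; C2 and C5 are set together in the cycloaddition by the acetonide-shielded face.

Key step: step 6

Remark on naming: ring atoms keep shikimate numbering (C1 carries C7; C1=C6 from the key step onward). β is the face carrying O3 and O4, α the opposite face. "The pentol" means 1-(hydroxymethyl)cyclohex-6-ene-2α,3β,4β,5α-tetrol. TBDPS = tert-butyldiphenylsilyl.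

**Route**

Step 1
Reactants: 1 (−)-shikimic acid
Product: 3 methyl 3,4-O-isopropylidene-shikimate, via methyl shikimate 2 (not isolated)
Conditions: CSA (cat.), MeOH, reflux; evaporate; 2,2-dimethoxypropane, CSA (cat.), acetone, rt; Et3N quench
Reagents that add atoms: methanol, CO; 2,2-dimethoxypropane, COC(C)(C)OC
Why: Fischer esterification followed by acid-catalysed transketalisation; the cis C3/C4 diol closes the dioxolane in preference to the trans C4/C5 pair, and no stereocentre is touched.

Step 2
Reactants: 3 methyl 3,4-O-isopropylidene-shikimate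
Product: 4 methyl 3,4-O-isopropylidene-5-O-(trifluoromethanesulfonyl)shikimate
Conditions: Tf2O, pyridine, CH2Cl2, −30 → 0 °C; crude product used at once
Reagents that add atoms: trifluoromethanesulfonic anhydride, O=S(=O)(OS(=O)(=O)C(F)(F)F)C(F)(F)F
Why: O-sulfonylation of the only free hydroxyl, with retention at C5 because the C–O bond is not broken.

Step 3
Reactants: 4 methyl 3,4-O-isopropylidene-5-O-(trifluoromethanesulfonyl)shikimate
Product: 5 methyl (3R,4S)-3,4-(isopropylidenedioxy)cyclohexa-1,5-diene-1-carboxylate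
Conditions: CsOAc, DMF, rt
Reagents that add atoms: none
Why: E2 elimination; the α-triflate at C5 is antiperiplanar to the β-hydrogen on C6 while H4 is syn to it, so only the C5=C6 alkene can form and the diene ends up conjugated with the ester.

Step 4
Reactants: 5 methyl (3R,4S)-3,4-(isopropylidenedioxy)cyclohexa-1,5-diene-1-carboxylate
Product: 6 [(3R,4S)-3,4-(isopropylidenedioxy)cyclohexa-1,5-dien-1-yl]methanol
Conditions: iBu2AlH (2.5 equiv), CH2Cl2, −78 °C; aq. KNaC4H4O6 work-up; used without storage
Reagents that add atoms: none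
Why: 1,2-reduction of the unsaturated ester by the aluminium hydride at low temperature; the neutral tartrate work-up avoids acid-triggered aromatisation of the dihydroarene acetonide.

Step 5
Reactants: 6 [(3R,4S)-3,4-(isopropylidenedioxy)cyclohexa-1,5-dien-1-yl]methanol; 7 benzoyl chloride
Product: 8 [(3R,4S)-3,4-(isopropylidenedioxy)cyclohexa-1,5-dien-1-yl]methyl benzoate
Conditions: BzCl, Et3N, DMAP (cat.), CH2Cl2, 0 °C
Reagents that add atoms: benzoyl chloride (7), O=C(Cl)c1ccccc1
Why: DMAP-catalysed acylation of the primary allylic alcohol under basic conditions that the acid-labile diene tolerates.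

Step 6
Reactants: 8 [(3R,4S)-3,4-(isopropylidenedioxy)cyclohexa-1,5-dien-1-yl]methyl benzoate; 9 dioxygen (singlet state generated in the flask)
Product: 10 [(2S,3S,4R,5R)-2,5-epidioxy-3,4-(isopropylidenedioxy)cyclohex-6-en-1-yl]methyl benzoate (peroxide bridge α, acetonide β)
Conditions: O2, tetraphenylporphyrin (cat.), visible light (white LED), CH2Cl2, −30 °C
Reagents that add atoms: dioxygen (9), O=O
Why: Triplet-excited tetraphenylporphyrin passes its energy to dioxygen, and the resulting singlet oxygen adds in a concerted suprafacial [4+2] cycloaddition across the s-cis-locked C2=C1–C6=C5 diene, forming the C2–O and C5–O bonds and moving the alkene to C1=C6; the closest known reaction type is the sensitised photooxygenation of cyclohexa-3,5-diene-1,2-diol acetonides to anti endoperoxides. The single new ring, the six-membered 1,2-dioxine of the 2,3-dioxabicyclo[2.2.2]oct-5-ene bridge, closes in this one pericyclic event as a hetero-Diels–Alder closure with O=O as the two-atom partner. C2 and C5 become stereocentres together: suprafacial addition makes the two new oxygens cis to each other, and the β-face cis-fused dioxolane at C3/C4, with its inward methyl group over the diene termini, sends the oxidant to the α face, so both oxygens end up trans to O3/O4. The step needs π-facial selectivity and cycloaddition in preference to the Schenck ene reaction at the C7 methylene or ring C–H bonds; the acetonide should secure the first, and the rigid cisoid ring diene, a non-polar solvent and low temperature the second. The C7 benzoate is a spectator, and having C7 at the alcohol rather than the ester oxidation level keeps the diene electron-rich enough to capture the short-lived oxidant quickly.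

Step 7
Reactants: 10 [(2S,3S,4R,5R)-2,5-epidioxy-3,4-(isopropylidenedioxy)cyclohex-6-en-1-yl]methyl benzoate
Product: 11 7-O-benzoyl-3,4-O-isopropylidene pentol, [(2S,3R,4S,5R)-2,5-dihydroxy-3,4-(isopropylidenedioxy)cyclohex-6-en-1-yl]methyl benzoate
Conditions: thiourea (2.2 equiv), MeOH, 0 °C → rt
Reagents that add atoms: none
Why: Thiourea reduction of the peroxide cleaves only the O–O bond, so both C–O bonds and the configurations at C2 and C5 are kept; the neutral medium leaves the benzoate, acetonide and alkene alone.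

Step 8
Reactants: 11 7-O-benzoyl-3,4-O-isopropylidene pentol
Product: 12 7-O-benzoyl-3,4-O-isopropylidene-5-O-TBDPS pentol
Conditions: TBDPSCl (1.05 equiv), imidazole, DMF, 0 °C
Reagents that add atoms: tert-butyl(chloro)diphenylsilane, CC(C)(C)[Si](Cl)(c1ccccc1)c1ccccc1
Why: Sterically controlled monosilylation; O5 adjoins the unsubstituted vinylic C6–H whereas O2 is flanked by the C1 benzoyloxymethyl branch, so the bulky silyl chloride should take the C5 hydroxyl.

Step 9
Reactants: 12 7-O-benzoyl-3,4-O-isopropylidene-5-O-TBDPS pentol; 7 benzoyl chloride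
Product: 13 2,7-di-O-benzoyl-3,4-O-isopropylidene-5-O-TBDPS pentol
Conditions: BzCl, pyridine, DMAP (cat.), CH2Cl2, 0 °C → rt
Reagents that add atoms: benzoyl chloride (7), O=C(Cl)c1ccccc1
Why: DMAP-catalysed acylation of the one remaining hydroxyl (O2); silyl ether and acetonide are inert to acylation conditions.

Step 10
Reactants: 13 2,7-di-O-benzoyl-3,4-O-isopropylidene-5-O-TBDPS pentol
Product: 14 2,7-di-O-benzoyl-5-O-TBDPS pentol (free 3β,4β-diol)
Conditions: TFA/H2O (9:1), CH2Cl2, 0 °C
Reagents that add atoms: none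
Why: Acid hydrolysis of the ketal; the tert-butyldiphenylsilyl ether and the benzoates withstand aqueous trifluoroacetic acid, and the trans-diaxial O2/O3 arrangement disfavours benzoyl migration.

Step 11
Reactants: 14 2,7-di-O-benzoyl-5-O-TBDPS pentol
Product: 16 3-O-acetyl-2,7-di-O-benzoyl-5-O-TBDPS pentol, via cyclic orthoacetate 15 (not isolated)
Conditions: MeC(OMe)3, CSA (cat.), CH2Cl2, rt; then AcOH/H2O (4:1), rt
Reagents that add atoms: trimethyl orthoacetate, CC(OC)(OC)OC; water, O
Why: Orthoester exchange ties the cis C3/C4 diol into a 2-methoxy-2-methyl-1,3-dioxolane, and its mild acid hydrolysis (dioxolan-2-ylium ion, then hemi-orthoester) opens regioselectively to the axial ester; in the favoured half-chair O2 is pseudoaxial (allylic strain against C7) and the O5 silyl ether pseudoequatorial, which makes O3 axial and O4 equatorial, so the acetyl group should stay on O3.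

Step 12
Reactants: 16 3-O-acetyl-2,7-di-O-benzoyl-5-O-TBDPS pentol
Product: 17 3-O-acetyl-2,7-di-O-benzoyl pentol, [(2S,3S,4S,5R)-3-acetoxy-2-(benzoyloxy)-4,5-dihydroxycyclohex-6-en-1-yl]methyl benzoate (target)
Conditions: HF·pyridine, pyridine, THF, 0 °C → rt (plastic vessel)
Reagents that add atoms: none
Why: Fluoride-driven Si–O cleavage in a mildly acidic, non-basic medium, chosen so that the acetate does not migrate from O3 to the neighbouring cis O4 and the benzoates stay in place.

**Compound list**

1 | (−)-shikimic acid, (3R,4S,5R)-3,4,5-trihydroxycyclohex-1-ene-1-carboxylic acid | OC(=O)C1=C[C@@H](O)[C@@H](O)[C@H](O)C1 | starting material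
2 | methyl shikimate | COC(=O)C1=C[C@@H](O)[C@@H](O)[C@H](O)C1 | intermediate (not isolated)
3 | methyl 3,4-O-isopropylidene-shikimate (3β,4β-acetonide, 5α-OH) | COC(=O)C1=C[C@H]2OC(C)(C)O[C@H]2[C@H](O)C1 | intermediate
4 | methyl 3,4-O-isopropylidene-5-O-(trifluoromethanesulfonyl)shikimate | COC(=O)C1=C[C@H]2OC(C)(C)O[C@H]2[C@H](OS(=O)(=O)C(F)(F)F)C1 | intermediate
5 | methyl (3R,4S)-3,4-(isopropylidenedioxy)cyclohexa-1,5-diene-1-carboxylate | COC(=O)C1=C[C@H]2OC(C)(C)O[C@H]2C=C1 | intermediate
6 | [(3R,4S)-3,4-(isopropylidenedioxy)cyclohexa-1,5-dien-1-yl]methanol | OCC1=C[C@H]2OC(C)(C)O[C@H]2C=C1 | intermediate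
7 | benzoyl chloride | O=C(Cl)c1ccccc1 | starting material
8 | [(3R,4S)-3,4-(isopropylidenedioxy)cyclohexa-1,5-dien-1-yl]methyl benzoate | CC1(C)O[C@H]2[C@@H](O1)C=CC(COC(=O)c1ccccc1)=C2 | intermediate (key-step precursor)
9 | dioxygen | O=O | starting material
10 | [(2S,3S,4R,5R)-2,5-epidioxy-3,4-(isopropylidenedioxy)cyclohex-6-en-1-yl]methyl benzoate (α-peroxide, β-acetonide) | CC1(C)O[C@H]2[C@@H](O1)[C@H]3C=C(COC(=O)c4ccccc4)[C@@H]2OO3 | intermediate (key-step product)
11 | 7-O-benzoyl-3,4-O-isopropylidene pentol (2α,5α-diol) | CC1(C)O[C@H]2[C@@H](O1)[C@H](O)C=C(COC(=O)c3ccccc3)[C@@H]2O | intermediate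
12 | 7-O-benzoyl-3,4-O-isopropylidene-5-O-TBDPS pentol | CC1(C)O[C@H]2[C@@H](O1)[C@H](O[Si](c3ccccc3)(c4ccccc4)C(C)(C)C)C=C(COC(=O)c5ccccc5)[C@@H]2O | intermediate
13 | 2,7-di-O-benzoyl-3,4-O-isopropylidene-5-O-TBDPS pentol | CC1(C)O[C@H]2[C@@H](O1)[C@H](O[Si](c3ccccc3)(c4ccccc4)C(C)(C)C)C=C(COC(=O)c5ccccc5)[C@@H]2OC(=O)c6ccccc6 | intermediate
14 | 2,7-di-O-benzoyl-5-O-TBDPS pentol | O[C@H]1[C@@H](O)[C@H](O[Si](c2ccccc2)(c3ccccc3)C(C)(C)C)C=C(COC(=O)c4ccccc4)[C@@H]1OC(=O)c5ccccc5 | intermediate
15 | 2,7-di-O-benzoyl-3,4-O-(1-methoxyethylidene)-5-O-TBDPS pentol (both epimers at the orthoester carbon) | COC1(C)O[C@H]2[C@@H](O1)[C@H](O[Si](c3ccccc3)(c4ccccc4)C(C)(C)C)C=C(COC(=O)c5ccccc5)[C@@H]2OC(=O)c6ccccc6 | intermediate (not isolated)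
16 | 3-O-acetyl-2,7-di-O-benzoyl-5-O-TBDPS pentol | CC(=O)O[C@H]1[C@@H](O)[C@H](O[Si](c2ccccc2)(c3ccccc3)C(C)(C)C)C=C(COC(=O)c4ccccc4)[C@@H]1OC(=O)c5ccccc5 | intermediate
17 | [(2S,3S,4S,5R)-3-acetoxy-2-(benzoyloxy)-4,5-dihydroxycyclohex-6-en-1-yl]methyl benzoate | CC(=O)O[C@H]1[C@@H](O)[C@H](O)C=C(COC(=O)c2ccccc2)[C@@H]1OC(=O)c1ccccc1 | target

**Count and risks**

Total step count: 12. Longest linear sequence: 12 steps (1 → 17).

Steps most likely to fail:

1. Step 8. The silyl chloride may not distinguish the two secondary allylic hydroxyls well enough, so that silylation at O2 and double silylation consume material. The fallback sets out from 11 and comes back at 13; it masks O7 and O2, the two oxygens that must both become benzoates, as a 1,3-diol pair instead of relying on steric bias. K2CO3 in MeOH at 0 °C removes the C7 benzoate to give the 3,4-O-isopropylidene pentol F1. Phenylboronic acid (toluene, MgSO4, rt) closes a six-membered cyclic boronate across O7 and O2, the 2,7-O-phenylboronate F2, in which O5 is the only free hydroxyl. TBDPSCl and imidazole then give the 5-O-TBDPS boronate F3. Exchange with pinacol releases the 3,4-O-isopropylidene-5-O-TBDPS pentol F4, and BzCl (2.5 equiv), pyridine and DMAP acylate both free hydroxyls to give 13.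

2. Step 11. The hemi-orthoester may collapse toward the equatorial oxygen, or the acetyl group may migrate from O3 to O4 during hydrolysis, giving the C4 acetate. The fallback sets out from 14 and comes back at 17; it blocks O4 and O5 together and acetylates O3 directly. HF·pyridine frees O5 to give the 2,7-di-O-benzoyl pentol F5. 2,2,3,3-Tetramethoxybutane, HC(OMe)3 and CSA in warm MeOH form the butane-2,3-diacetal on the trans-diequatorial O4/O5 pair, the selectivity such diacetals show with shikimate esters, giving the 4,5-diacetal F6 with O3 as the only free hydroxyl. Ac2O, pyridine and DMAP give the 3-O-acetyl 4,5-diacetal F7, and TFA/H2O (9:1) at 0 °C removes the diacetal to give 17.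

3. Step 6. Diene 8 may be lost by [4+2] dimerisation or acid-triggered aromatisation (loss of acetone) before or during irradiation, or the Schenck ene pathway at the benzoyloxymethyl group may compete with cycloaddition. The fallback sets out from 6 and comes back at 10; it oxygenates the diene one step earlier. Crude alcohol 6 is irradiated directly with O2 and tetraphenylporphyrin in CH2Cl2 at −30 °C to give the endoperoxide alcohol F8, which can no longer dimerise or aromatise. F8 is then benzoylated with 7 (pyridine, CH2Cl2, −20 °C; a weak base, to avoid Kornblum–DeLaMare cleavage of the peroxide) to give 10.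

**Further compounds**

F1 | step 8 | 3,4-O-isopropylidene pentol (2α,5α,7-triol) | CC1(C)O[C@H]2[C@@H](O1)[C@H](O)C=C(CO)[C@@H]2O
F2 | step 8 | 3,4-O-isopropylidene-2,7-O-(phenylboranediyl) pentol | CC1(C)O[C@H]2[C@@H](O1)[C@H](O)C=C3COB(c4ccccc4)O[C@H]23
F3 | step 8 | 3,4-O-isopropylidene-2,7-O-(phenylboranediyl)-5-O-TBDPS pentol | CC1(C)O[C@H]2[C@@H](O1)[C@H](O[Si](c5ccccc5)(c6ccccc6)C(C)(C)C)C=C3COB(c4ccccc4)O[C@H]23
F4 | step 8 | 3,4-O-isopropylidene-5-O-TBDPS pentol (2,7-diol) | CC1(C)O[C@H]2[C@@H](O1)[C@H](O[Si](c3ccccc3)(c4ccccc4)C(C)(C)C)C=C(CO)[C@@H]2O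
F5 | step 11 | 2,7-di-O-benzoyl pentol (3β,4β,5α-triol) | O[C@H]1[C@@H](O)[C@H](O)C=C(COC(=O)c2ccccc2)[C@@H]1OC(=O)c3ccccc3
F6 | step 11 | 2,7-di-O-benzoyl-4,5-O-[(2S,3S)-2,3-dimethoxybutane-2,3-diyl] pentol | O[C@H]1[C@H]2O[C@](C)(OC)[C@@](C)(OC)O[C@@H]2C=C(COC(=O)c3ccccc3)[C@@H]1OC(=O)c4ccccc4
F7 | step 11 | 3-O-acetyl-2,7-di-O-benzoyl-4,5-O-[(2S,3S)-2,3-dimethoxybutane-2,3-diyl] pentol | CC(=O)O[C@H]1[C@H]2O[C@](C)(OC)[C@@](C)(OC)O[C@@H]2C=C(COC(=O)c3ccccc3)[C@@H]1OC(=O)c4ccccc4
F8 | step 6 | [(2S,3S,4R,5R)-2,5-epidioxy-3,4-(isopropylidenedioxy)cyclohex-6-en-1-yl]methanol | CC1(C)O[C@H]2[C@@H](O1)[C@H]3C=C(CO)[C@@H]2OO3
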